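**Plan**
- Cuts (labdane numbering): C13–C14 (vinyl) and the O3–acetyl bond last; C4–C18 and C4–C19 in ring A; C10–C20 together with a temporary C5–C20 bond (a cyclopropane fused across C5/C10); C9–C11 (side chain); C8–O8 and C8–C17.
- Enabling feature: ring carbons C1–C10 with oxygen at C3 para to C10 are the skeleton of 6-methoxy-1-tetralone. C10 can therefore stay trigonal (arene, then the tetrasubstituted C5=C10 alkene shared by rings A and B) until C8 and C9 are fixed, and C20 is then added to that alkene as a methylene.
- Forward order: ring B is functionalised on the tetralone (C17, O8), the C11–C13/C16 chain is joined at C9, ring A is dearomatised and ketalised, the cyclopropane is closed on C5=C10 and opened by acid to the C10-methyl 4-en-3-one, ring A receives C19, H5, C18 and the C3 alcohol, and the diene is made last.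
- Stereochemistry: C8 by reagent-controlled enolate hydroxylation; C9 by hydrogenation anti to the C8 silyloxy group; C10 by carbenoid attack on the alkene face opposite the C9 chain; C5 by trans-selective Li/NH3 reduction; C4 by enolate hydroxymethylation anti to C20; C3 by axial hydride delivery.

Key step: step 9

Convention: labdane numbering is used for all bicyclic compounds; "lower face" is the face carrying H9, C17 and C20 in the target, "upper face" the one carrying O8, the C9 chain, H5 and C18; TBS = tert-butyldimethylsilyl.

Assumption: the antipode of (8,8-dichlorocamphorylsulfonyl)oxaziridine that oxidises the enolate of 3 to the (2S) alcohol is taken to be the one derived from (1R)-(−)-10-camphorsulfonic acid; should the sense be the reverse, its mirror image is used.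

**Step 1**
Reactants: 1 6-methoxy-1-tetralone
Product: 3 rac-6-methoxy-2-methyl-1-tetralone, via lithium enolate 2 (not isolated)
Conditions: LiN(i-Pr)2, THF, −78 °C; MeI, −78 → 0 °C
Reagents that add atoms: iodomethane, CI
Why: Alkylation of a preformed lithium enolate: C8 is the only enolisable position of the aryl ketone, so one equivalent of base and iodomethane should give the monomethyl ketone, whose new centre is racemic and is flattened again in step 2.

**Step 2**
Reactants: 3 rac-6-methoxy-2-methyl-1-tetralone
Product: 5 (2S)-2-hydroxy-6-methoxy-2-methyl-1-tetralone, via sodium enolate 4 (not isolated)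
Conditions: NaN(SiMe3)2, THF, −78 °C; (8,8-dichlorocamphorylsulfonyl)oxaziridine, −78 °C; NH4Cl (aq)
Reagents that add atoms: (8,8-dichlorocamphorylsulfonyl)oxaziridine from (1R)-(−)-10-camphorsulfonic acid, CC1(C)[C@H]2CC[C@@]13CS(=O)(=O)N4O[C@]34C2(Cl)Cl
Why: Davis asymmetric enolate hydroxylation: the ring-locked tetrasubstituted sodium enolate attacks the oxaziridine oxygen in an SN2-type step and the dichlorinated camphor framework blocks one enolate face, so that O8 should enter C8 with the (S) configuration, as established for 2-methyl-1-tetralone itself.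

**Step 3**
Reactants: 5 (2S)-2-hydroxy-6-methoxy-2-methyl-1-tetralone
Product: 6 (2S)-2-(TBS-oxy)-6-methoxy-2-methyl-1-tetralone
Conditions: TBSOTf, 2,6-lutidine, CH2Cl2, 0 → 25 °C
Reagents that add atoms: tert-butyldimethylsilyl triflate, CC(C)(C)[Si](C)(C)OS(=O)(=O)C(F)(F)F
Why: Silyl triflate silylation, the standard way to protect a hindered tertiary carbinol, gives a bulky, poorly coordinating ether that prevents pinacol chemistry in step 5, screens the upper face in steps 6 and 9 and is stable to every condition up to step 20.

**Step 4**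
Reactants: 6 (2S)-2-(TBS-oxy)-6-methoxy-2-methyl-1-tetralone; 7 2-(2-bromoethyl)-2-methyl-1,3-dioxolane
Product: 10 tertiary benzylic alcohol (both C9 epimers), via Grignard reagent 8 (not isolated), via organocerium reagent 9 (not isolated)
Conditions: 7, Mg, THF, 25 °C; CeCl3, THF, −78 °C; 6, −78 → −40 °C; NH4Cl (aq)
Reagents that add atoms: 2-(2-bromoethyl)-2-methyl-1,3-dioxolane (7), CC1(CCBr)OCCO1
Why: Organocerium addition to a ketone: transmetallation of the Grignard reagent to cerium suppresses β-hydride reduction of the hindered, non-enolisable aryl ketone, so the C9–C11 bond should form by simple 1,2-addition, and the configuration of the new carbinol centre is irrelevant because C9 becomes trigonal in step 5.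

**Step 5**
Reactants: 10 tertiary benzylic alcohol
Product: 11 exocyclic C9=C11 alkene (E/Z mixture)
Conditions: Burgess reagent, toluene, 60 °C
Reagents that add atoms: none
Why: Burgess dehydration, a syn elimination under neutral conditions, should give only the exocyclic C9=C11 alkene because C8 is quaternary and C10 is aromatic, and it avoids a free p-anisyl-stabilised cation at C9 that could trigger a semipinacol shift from C8.

**Step 6**
Reactants: 11 exocyclic C9=C11 alkene
Product: 12 (1R,2S)-tetralin with the side chain on C9 (naphthalene C1)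
Conditions: H2 (1 atm), Pt/C, EtOAc, 25 °C
Reagents that add atoms: none
Why: Heterogeneous catalytic hydrogenation with syn addition from the less hindered face: beside the exocyclic alkene the C8–O bond prefers the pseudoaxial position, so the OTBS group covers the upper face and hydrogen should be delivered to C9 from the lower face, placing H9 cis to C17 and the chain cis to O8 from either alkene isomer, while platinum is used because it is much less prone than palladium to cleave the allylic C8–O bond.

**Step 7**
Reactants: 12 (1R,2S)-tetralin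
Product: 13 2,5(10)-dienol methyl ether
Conditions: Li, NH3 (l), THF, t-BuOH, −78 → −33 °C; MeOH
Reagents that add atoms: none
Why: Birch reduction of an anisole: the ring is protonated at C1 and C4, which leaves the methyl enol ether C2=C3 and the tetrasubstituted C5=C10 alkene exactly as in the reduction of estradiol methyl ether, and the silyl ether, the dioxolane and the two stereocentres are inert to lithium in ammonia.

**Step 8**
Reactants: 13 2,5(10)-dienol methyl ether
Product: 14 C5=C10 alkene with dioxolanes at C3 and C13 and OTBS at C8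
Conditions: HOCH2CH2OH, PPTS (cat.), THF, 25 °C
Reagents that add atoms: ethylene glycol, OCCO
Why: Acid-catalysed transketalisation of an enol ether: protonation at C2 gives the C3 oxocarbenium ion, which ethylene glycol captures as the dioxolane, and the non-conjugated tetrasubstituted C5=C10 alkene stays in place because no ketone is ever freed that could draw it into conjugation.

**Step 9**
Reactants: 14 C5=C10 alkene bis-ketal; 15 diiodomethane
Product: 17 5,10-methano (cyclopropane) bis-ketal with C20 on the lower face, via zinc carbenoid 16 (not isolated)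
Conditions: Et2Zn, CH2I2, ClCH2CH2Cl, 0 → 25 °C
Reagents that add atoms: diiodomethane (15), ICI
Why: Et2Zn and CH2I2 give the carbenoid EtZnCH2I (16), which transfers CH2 to the electron-rich tetrasubstituted C5=C10 alkene through the concerted butterfly transition state of the Simmons–Smith (Furukawa) cyclopropanation, the closest precedent being the methylenation of steroidal 5(10)-enes obtained by Birch reduction. The three-membered ring closes in one suprafacial [2+1] event in which C10–C20 and C5–C20 form together, so no separate exo or endo ring closure is involved. C5 and C10 are created together and cis to each other by the syn addition, and their absolute sense follows solely from the alkene face that is attacked. The selectivity needed is attack on the lower face, and ring B secures it: in one half-chair A(1,2) strain against the C1 methylene holds the C9 chain pseudoaxial on the upper face directly beside C10, and in the other half-chair the OTBS group is axial on that same face, so the upper face is screened in both conformers while the lower face is open in the conformer that has C17 equatorial. The tertiary silyl ether on O8 is too hindered to bind zinc and the two C3 ketal oxygens lie one on each face, so coordination can accelerate the reaction without biasing it. C5=C10 is the only alkene in 14, so chemoselectivity is not in question.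

**Step 10**
Reactants: 17 5,10-methano bis-ketal
Product: 19 C10-methyl 4-ene-3,13-dione with OTBS at C8, via cyclopropyl diketone 18 (not isolated)
Conditions: 2 M HCl (aq), THF, 45 °C
Reagents that add atoms: water, O
Why: Ketal hydrolysis followed by the acid-catalysed isomerisation of a β,γ-cyclopropyl ketone to a γ-methyl enone, known from 5,10-methano steroids: the C3 ketone enolises toward C4, protonation at C20 breaks the strained C5–C20 bond and leaves C20 as the methyl group on C10 with C10 unchanged, while the hindered tertiary TBS ether is expected to survive the dilute acid.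

**Step 11**
Reactants: 19 4-ene-3,13-dione
Product: 20 4-en-3-one with the C13 ketone as its dioxolane
Conditions: (Me3SiOCH2)2, TMSOTf (cat.), CH2Cl2, −78 °C; pyridine
Reagents that add atoms: 1,2-bis(trimethylsilyloxy)ethane, C[Si](C)(C)OCCO[Si](C)(C)C
Why: Silyl triflate-catalysed ketalisation with the bis-silyl ether of ethylene glycol is selective at low temperature for the saturated methyl ketone over the less electrophilic conjugated enone, so C13 is masked again for the enolate and dissolving-metal steps.

**Step 12**
Reactants: 20 4-en-3-one C13 ketal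
Product: 23 4-methyl-4-en-3-one, via potassium dienolate 21 (not isolated), via deconjugated 4-methyl ketone 22 (not isolated)
Conditions: KOt-Bu, t-BuOH, 25 °C; MeI (slow addition)
Reagents that add atoms: iodomethane, CI
Why: Alkylation of the extended dienolate of a 4-en-3-one, which reacts at the α-carbon C4 and whose deconjugated product is returned to the conjugated 4-methyl enone by the base, with slow addition of one equivalent of iodomethane to limit a second methylation.

**Step 13**
Reactants: 23 4-methyl-4-en-3-one; 24 formaldehyde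
Product: 26 trans-fused 18-hydroxy-3-ketone, via lithium enolate 25 (not isolated)
Conditions: Li, NH3 (l), THF, t-BuOH (1 equiv), −78 °C; isoprene; NH3 removed; CH2O (g), THF, −78 → −30 °C; NH4Cl (aq)
Reagents that add atoms: formaldehyde (24), C=O
Why: Dissolving-metal reduction of an enone with in situ aldol trapping (reductive hydroxymethylation): C5 is protonated from the upper face to give the trans ring fusion, since the only other stereoelectronically allowed mode would force C4 syn-axial to the C9 chain, and the regiodefined C3 enolate then adds formaldehyde at C4 anti to the axial C20 methyl, which puts C18 equatorial on the upper face and C19 axial on the lower face.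

**Step 14**
Reactants: 26 18-hydroxy-3-ketone
Product: 27 3,18-diol
Conditions: NaBH4, MeOH, 0 °C
Reagents that add atoms: none
Why: Borohydride reduction of a cyclohexanone by axial hydride attack: the upper face of C3 is free while the lower face is guarded by the axial C19 and C20 methyl groups, so the equatorial lower-face alcohol should form, as with 4,4-disubstituted 3-oxo triterpenoids, and reducing the β-hydroxy ketone directly after its formation also removes the retro-aldol risk.

**Step 15**
Reactants: 27 3,18-diol
Product: 28 18-O-TBS ether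
Conditions: TBSCl, imidazole, DMF, 0 °C
Reagents that add atoms: tert-butyldimethylsilyl chloride, CC(C)(C)[Si](C)(C)Cl
Why: Chemoselective silylation: the primary C18 hydroxyl reacts with TBSCl much faster than the secondary C3 hydroxyl beside the quaternary C4, which differentiates the two oxygens for step 16.

**Step 16**
Reactants: 28 18-O-TBS ether
Product: 29 3-acetate
Conditions: Ac2O, pyridine, DMAP (cat.), 25 °C
Reagents that add atoms: acetic anhydride, CC(=O)OC(C)=O
Why: DMAP-catalysed acylation of the only free hydroxyl group installs the C3 acetate of the target.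

**Step 17**
Reactants: 29 3-acetate
Product: 30 C13 methyl ketone
Conditions: PPTS, acetone/H2O, 50 °C
Reagents that add atoms: water, O
Why: Acid-catalysed ketal exchange with acetone and water frees the C13 methyl ketone under conditions that the neopentyl and the tertiary TBS ether and the acetate should tolerate.

**Step 18**
Reactants: 30 C13 methyl ketone
Product: 32 C13(16) enol triflate, via potassium enolate 31 (not isolated)
Conditions: KN(SiMe3)2, THF, −78 °C; N-(5-chloro-2-pyridyl)triflimide, −78 °C; NH4Cl (aq)
Reagents that add atoms: N-(5-chloro-2-pyridyl)bis(trifluoromethanesulfonyl)imide, FC(F)(F)S(=O)(=O)N(c1ccc(Cl)cn1)S(=O)(=O)C(F)(F)F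
Why: Kinetic enolate formation and O-sulfonylation: the hindered silylamide removes a proton from the C16 methyl group and not from C12, the triflimide traps the terminal enolate at −78 °C before it can equilibrate, and the acetate, several pK units less acidic than the ketone, should be left alone by one equivalent of base.

**Step 19**
Reactants: 32 C13(16) enol triflate
Product: 33 8,18-bis-O-TBS ether of the target
Conditions: Bu3SnCH=CH2, Pd(PPh3)4 (cat.), LiCl, THF, 60 °C
Reagents that add atoms: tributyl(vinyl)stannane, C=C[Sn](CCCC)(CCCC)CCCC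
Why: Stille coupling of an alkenyl triflate with a vinylstannane, run with LiCl under neutral conditions, forms the C13–C14 bond and with it the 2-substituted 1,3-diene without touching the acetate or the silyl ethers.

**Step 20**
Reactants: 33 8,18-bis-O-TBS ether
Product: 34 target, (3R,4S,5S,8S,9R,10R)-3-acetoxylabda-13(16),14-diene-8,18-diol
Conditions: HF·pyridine, pyridine, THF, 0 → 25 °C
Reagents that add atoms: none
Why: Fluoride-induced desilylation: HF·pyridine cleaves the primary and the hindered tertiary TBS ether, and its buffered acidic medium avoids the base-promoted acetyl migration from O3 to O18 that tetrabutylammonium fluoride could cause.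

**Compound list**
1 | 6-methoxy-3,4-dihydronaphthalen-1(2H)-one (6-methoxy-1-tetralone) | COc1ccc2C(=O)CCCc2c1 | starting material
2 | lithium enolate of 1 (not isolated) | COc1ccc2C(O[Li])=CCCc2c1 | intermediate
3 | rac-6-methoxy-2-methyl-3,4-dihydronaphthalen-1(2H)-one | COc1ccc2C(=O)C(C)CCc2c1 | intermediate
4 | sodium enolate of 3 (not isolated) | COc1ccc2C(O[Na])=C(C)CCc2c1 | intermediate
5 | (2S)-2-hydroxy-6-methoxy-2-methyl-3,4-dihydronaphthalen-1(2H)-one | COc1ccc2C(=O)[C@@](C)(O)CCc2c1 | intermediate
6 | (2S)-2-[(tert-butyldimethylsilyl)oxy]-6-methoxy-2-methyl-3,4-dihydronaphthalen-1(2H)-one | COc1ccc2C(=O)[C@@](C)(O[Si](C)(C)C(C)(C)C)CCc2c1 | intermediate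
7 | 2-(2-bromoethyl)-2-methyl-1,3-dioxolane | CC1(CCBr)OCCO1 | starting material
8 | [2-(2-methyl-1,3-dioxolan-2-yl)ethyl]magnesium bromide (not isolated) | CC1(CC[Mg]Br)OCCO1 | intermediate
9 | dichloro[2-(2-methyl-1,3-dioxolan-2-yl)ethyl]cerium (not isolated) | CC1(CC[Ce](Cl)Cl)OCCO1 | intermediate
10 | (2S)-2-(TBS-oxy)-6-methoxy-2-methyl-1-[2-(2-methyl-1,3-dioxolan-2-yl)ethyl]-1,2,3,4-tetrahydronaphthalen-1-ol, both epimers at C1 (labdane C9) | CC1(OCCO1)CCC2(O)c3ccc(OC)cc3CC[C@]2(C)O[Si](C)(C)C(C)(C)C | intermediate
11 | tert-butyl{[(2S)-6-methoxy-2-methyl-1-[2-(2-methyl-1,3-dioxolan-2-yl)ethylidene]-1,2,3,4-tetrahydronaphthalen-2-yl]oxy}dimethylsilane, E/Z mixture | CC1(OCCO1)CC=C2c3ccc(OC)cc3CC[C@]2(C)O[Si](C)(C)C(C)(C)C | intermediate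
12 | tert-butyl{[(1R,2S)-6-methoxy-2-methyl-1-[2-(2-methyl-1,3-dioxolan-2-yl)ethyl]-1,2,3,4-tetrahydronaphthalen-2-yl]oxy}dimethylsilane (H9 lower face, chain and O8 upper face) | CC1(OCCO1)CC[C@@H]2c3ccc(OC)cc3CC[C@]2(C)O[Si](C)(C)C(C)(C)C | intermediate
13 | tert-butyl{[(1R,2S)-6-methoxy-2-methyl-1-[2-(2-methyl-1,3-dioxolan-2-yl)ethyl]-1,2,3,4,5,8-hexahydronaphthalen-2-yl]oxy}dimethylsilane (enol ether C2=C3, alkene C5=C10) | CC1(OCCO1)CC[C@@H]2C3=C(CC(OC)=CC3)CC[C@]2(C)O[Si](C)(C)C(C)(C)C | intermediate
14 | (8S,9R)-8-(TBS-oxy)-14,15,18,19,20-pentanorlabd-5(10)-ene-3,13-dione bis(ethylene ketal) | CC1(OCCO1)CC[C@@H]2C3=C(CC4(CC3)OCCO4)CC[C@]2(C)O[Si](C)(C)C(C)(C)C | intermediate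
15 | diiodomethane | ICI | starting material
16 | ethyl(iodomethyl)zinc (not isolated) | CC[Zn]CI | intermediate
17 | (5R,8S,9R,10R)-8-(TBS-oxy)-5,20-cyclo-14,15,18,19-tetranorlabdane-3,13-dione bis(ethylene ketal), cyclopropane CH2 (C20) on the lower face | CC1(OCCO1)CC[C@@H]2[C@@]34C[C@@]3(CC5(CC4)OCCO5)CC[C@]2(C)O[Si](C)(C)C(C)(C)C | intermediate
18 | (5R,8S,9R,10R)-8-(TBS-oxy)-5,20-cyclo-14,15,18,19-tetranorlabdane-3,13-dione (not isolated) | CC(=O)CC[C@@H]1[C@@]23C[C@@]2(CC(=O)CC3)CC[C@]1(C)O[Si](C)(C)C(C)(C)C | intermediate
19 | (8S,9R,10S)-8-(TBS-oxy)-14,15,18,19-tetranorlabd-4-ene-3,13-dione (C20 methyl on the lower face) | CC(=O)CC[C@@H]1[C@]2(C)CCC(=O)C=C2CC[C@]1(C)O[Si](C)(C)C(C)(C)C | intermediate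
20 | 13-ethylene ketal of 19 | CC1(OCCO1)CC[C@@H]2[C@]3(C)CCC(=O)C=C3CC[C@]2(C)O[Si](C)(C)C(C)(C)C | intermediate
21 | potassium 3,5-dienolate of 20 (not isolated) | CC1(OCCO1)CC[C@@H]2[C@]3(C)CCC(O[K])=CC3=CC[C@]2(C)O[Si](C)(C)C(C)(C)C | intermediate
22 | 4-methyl-5-en-3-one from 21, both C4 epimers (not isolated) | CC1(OCCO1)CC[C@@H]2[C@]3(C)CCC(=O)C(C)C3=CC[C@]2(C)O[Si](C)(C)C(C)(C)C | intermediate
23 | (8S,9R,10S)-8-(TBS-oxy)-14,15,18-trinorlabd-4-ene-3,13-dione 13-ethylene ketal (C19 methyl on C4) | CC1(OCCO1)CC[C@@H]2[C@]3(C)CCC(=O)C(C)=C3CC[C@]2(C)O[Si](C)(C)C(C)(C)C | intermediate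
24 | formaldehyde | C=O | starting material
25 | lithium 3-enolate of the trans-fused ketone, H5 on the upper face (not isolated) | CC1(OCCO1)CC[C@@H]2[C@]3(C)CCC(O[Li])=C(C)[C@H]3CC[C@]2(C)O[Si](C)(C)C(C)(C)C | intermediate
26 | (4S,5S,8S,9R,10R)-8-(TBS-oxy)-18-hydroxy-14,15-dinorlabdane-3,13-dione 13-ethylene ketal | CC1(OCCO1)CC[C@@H]2[C@]3(C)CCC(=O)[C@](C)(CO)[C@H]3CC[C@]2(C)O[Si](C)(C)C(C)(C)C | intermediate
27 | (3R,4S,5S,8S,9R,10R)-8-(TBS-oxy)-3,18-dihydroxy-14,15-dinorlabdan-13-one ethylene ketal | CC1(OCCO1)CC[C@@H]2[C@]3(C)CC[C@@H](O)[C@](C)(CO)[C@H]3CC[C@]2(C)O[Si](C)(C)C(C)(C)C | intermediate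
28 | 18-O-TBS ether of 27 | CC1(OCCO1)CC[C@@H]2[C@]3(C)CC[C@@H](O)[C@](C)(CO[Si](C)(C)C(C)(C)C)[C@H]3CC[C@]2(C)O[Si](C)(C)C(C)(C)C | intermediate
29 | 3-O-acetate of 28 | CC1(OCCO1)CC[C@@H]2[C@]3(C)CC[C@@H](OC(C)=O)[C@](C)(CO[Si](C)(C)C(C)(C)C)[C@H]3CC[C@]2(C)O[Si](C)(C)C(C)(C)C | intermediate
30 | (3R,4S,5S,8S,9R,10R)-3-acetoxy-8,18-bis(TBS-oxy)-14,15-dinorlabdan-13-one | CC(=O)CC[C@@H]1[C@]2(C)CC[C@@H](OC(C)=O)[C@](C)(CO[Si](C)(C)C(C)(C)C)[C@H]2CC[C@]1(C)O[Si](C)(C)C(C)(C)C | intermediate
31 | potassium enolate of 30 at C13/C16 (not isolated) | C=C(O[K])CC[C@@H]1[C@]2(C)CC[C@@H](OC(C)=O)[C@](C)(CO[Si](C)(C)C(C)(C)C)[C@H]2CC[C@]1(C)O[Si](C)(C)C(C)(C)C | intermediate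
32 | (3R,4S,5S,8S,9R,10R)-3-acetoxy-8,18-bis(TBS-oxy)-14,15-dinorlabd-13(16)-en-13-yl triflate | C=C(OS(=O)(=O)C(F)(F)F)CC[C@@H]1[C@]2(C)CC[C@@H](OC(C)=O)[C@](C)(CO[Si](C)(C)C(C)(C)C)[C@H]2CC[C@]1(C)O[Si](C)(C)C(C)(C)C | intermediate
33 | (3R,4S,5S,8S,9R,10R)-8,18-bis(TBS-oxy)labda-13(16),14-dien-3-yl acetate | C=CC(=C)CC[C@@H]1[C@]2(C)CC[C@@H](OC(C)=O)[C@](C)(CO[Si](C)(C)C(C)(C)C)[C@H]2CC[C@]1(C)O[Si](C)(C)C(C)(C)C | intermediate
34 | (3R,4S,5S,8S,9R,10R)-8,18-dihydroxylabda-13(16),14-dien-3-yl acetate (CNP0313672.1) | C=CC(=C)CC[C@@H]1[C@]2(C)CC[C@@H](OC(C)=O)[C@](C)(CO)[C@H]2CC[C@]1(C)O | target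

**Step count:** 20 steps in total; the longest linear sequence is 20 steps (1 → 34); compounds 7, 15 and 24 are commercial and enter directly.

**Steps most likely to fail**

Step 9. The risk is poor facial discrimination, or sluggish methylene transfer, at the hindered tetrasubstituted alkene, because steric screening by ring B is the only control element. The fallback replaces steric control by hydroxyl direction, as practised on steroidal 5(10)-en-3-ols. It sets out from 13: oxalic acid in aqueous THF hydrolyses only the enol ether and should give the β,γ-unsaturated ketone F1. NaBH4 reduces it to the C3 alcohols, from which the lower-face epimer, homoallylic alcohol F2, is separated; the other epimer is returned to F1 with Dess–Martin periodinane. Et2Zn and CH2I2 then form the zinc alkoxide of F2, which should deliver carbenoid 16 to the face of the hydroxyl group and give the lower-face cyclopropyl carbinol F3. Dess–Martin oxidation gives the cyclopropyl ketone F4. Treating F4 under the conditions of step 10 hydrolyses the side-chain dioxolane and opens the ring, and the route is rejoined at 19.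

Step 6. The risk is insufficient facial selectivity at the exocyclic alkene (or hydrogenolysis of the allylic C8–O bond), which would erode the C9 configuration. The fallback sets C8 and C9 together through an epoxide and a stereospecific C–O hydrogenolysis. It sets out from 3: organocerium reagent 9 is added to give the tertiary alcohol F5. Dehydration with catalytic TsOH in benzene containing ethylene glycol gives the thermodynamically preferred endocyclic tetrasubstituted styrene F6. Shi epoxidation (fructose-derived ketone, KHSO5, K2CO3 buffer), with the catalyst antipode that oxidises the upper face, should give the epoxide F7 with oxygen on the upper face of C8 and C9. Hydrogenolysis of the benzylic C9–O bond over Pd/C proceeds with inversion and should give the alcohol F8 with H9 on the lower face and the chain cis to O8. Silylation with TBSOTf and 2,6-lutidine returns to 12.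

Step 20. The risk is incomplete cleavage of the very hindered tertiary silyl ether, or acid damage to the diene and the tertiary carbinol if the cleavage has to be forced. The fallback exchanges the robust silyl groups for labile ones before the diene exists. It sets out from 29: aqueous HF in MeCN removes both TBS groups and the dioxolane and should give the dihydroxy ketone F9. TESOTf and 2,6-lutidine at −78 °C silylate the primary and the tertiary hydroxyl to give the bis(triethylsilyl) ether F10. Enolisation with KN(SiMe3)2 as in step 18 gives the potassium enolate F11, which is trapped with the same triflimide as the enol triflate F12. Stille coupling as in step 19 gives the bis(triethylsilyl) diene F13. Brief exposure to HF·pyridine in THF at 0 °C removes both triethylsilyl groups and the route arrives at 34.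

**Further compounds**
F1 | step 9 | (8S,9R)-8-(TBS-oxy)-14,15,18,19,20-pentanorlabd-5(10)-ene-3,13-dione 13-ethylene ketal | CC1(OCCO1)CC[C@@H]2C3=C(CC(=O)CC3)CC[C@]2(C)O[Si](C)(C)C(C)(C)C
F2 | step 9 | 3-hydroxy (lower face) 5(10)-ene from F1 | CC1(OCCO1)CC[C@@H]2C3=C(C[C@H](O)CC3)CC[C@]2(C)O[Si](C)(C)C(C)(C)C
F3 | step 9 | 5,10-methano (lower face) 3-ol from F2 | CC1(OCCO1)CC[C@@H]2[C@@]34C[C@@]3(C[C@H](O)CC4)CC[C@]2(C)O[Si](C)(C)C(C)(C)C
F4 | step 9 | 5,10-methano 3-ketone with C13 dioxolane and 8-OTBS | CC1(OCCO1)CC[C@@H]2[C@@]34C[C@@]3(CC(=O)CC4)CC[C@]2(C)O[Si](C)(C)C(C)(C)C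
F5 | step 6 | 6-methoxy-2-methyl-1-[2-(2-methyl-1,3-dioxolan-2-yl)ethyl]-1,2,3,4-tetrahydronaphthalen-1-ol (stereoisomer mixture) | COc1ccc2c(c1)CCC(C)C2(O)CCC1(C)OCCO1
F6 | step 6 | 7-methoxy-3-methyl-4-[2-(2-methyl-1,3-dioxolan-2-yl)ethyl]-1,2-dihydronaphthalene (C8=C9 alkene) | COc1ccc2c(c1)CCC(C)=C2CCC1(C)OCCO1
F7 | step 6 | 8,9-epoxide of F6 with oxygen on the upper face | CC1(OCCO1)CC[C@]23O[C@@]2(C)CCc4cc(OC)ccc34
F8 | step 6 | (1R,2S)-6-methoxy-2-methyl-1-[2-(2-methyl-1,3-dioxolan-2-yl)ethyl]-1,2,3,4-tetrahydronaphthalen-2-ol | CC1(OCCO1)CC[C@@H]2c3ccc(OC)cc3CC[C@]2(C)O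
F9 | step 20 | (3R,4S,5S,8S,9R,10R)-3-acetoxy-8,18-dihydroxy-14,15-dinorlabdan-13-one | CC(=O)CC[C@@H]1[C@]2(C)CC[C@@H](OC(C)=O)[C@](C)(CO)[C@H]2CC[C@]1(C)O
F10 | step 20 | 8,18-bis-O-triethylsilyl ether of F9 | CC(=O)CC[C@@H]1[C@]2(C)CC[C@@H](OC(C)=O)[C@](C)(CO[Si](CC)(CC)CC)[C@H]2CC[C@]1(C)O[Si](CC)(CC)CC
F11 | step 20 | potassium enolate of F10 at C13/C16 | C=C(O[K])CC[C@@H]1[C@]2(C)CC[C@@H](OC(C)=O)[C@](C)(CO[Si](CC)(CC)CC)[C@H]2CC[C@]1(C)O[Si](CC)(CC)CC
F12 | step 20 | C13(16) enol triflate from F11 | C=C(OS(=O)(=O)C(F)(F)F)CC[C@@H]1[C@]2(C)CC[C@@H](OC(C)=O)[C@](C)(CO[Si](CC)(CC)CC)[C@H]2CC[C@]1(C)O[Si](CC)(CC)CC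
F13 | step 20 | 8,18-bis-O-triethylsilyl ether of the target | C=CC(=C)CC[C@@H]1[C@]2(C)CC[C@@H](OC(C)=O)[C@](C)(CO[Si](CC)(CC)CC)[C@H]2CC[C@]1(C)O[Si](CC)(CC)CC
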